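**Analysis of the target**

Compound 19 is a flavanone, a 2,3-dihydrochromen-4-one. Ring A carries hydroxyls at C5 and C7, ring C holds the C4 ketone and the ring oxygen O1, and ring B sits on C2. Ring B is a 1,3,4,5-tetrasubstituted benzene: a 4'-methoxy group flanked by a 3'-[(E)-3-hydroxy-3-methylbut-1-enyl] chain and a 5'-prenyl group. The only stereocentre is C2 (S). It is benzylic, bonded to O1 and β to the ketone, so base can open ring C by β-elimination to the 2'-hydroxychalcone and close it again with loss of configuration, and the para-methoxy group of ring B makes the C2–O1 bond ionisable in acid. The tertiary allylic alcohol conjugated to ring B ionises readily in acid, and the prenyl alkene tolerates neither strong acid nor hydrogenation. Methyl ethers cannot serve on ring A because the 4'-methoxy group must survive. The difficulty is therefore to set C2 in the presence of three C=C bonds without hydrogenation, without acid, and without base once C2 exists. The strategy rests on two features: the C4 carbonyl lies between aromatic C4a and C3, and ring A is symmetric about the C4a–C7 axis once O1 is disconnected. A phloroglucinol iodinated at the future C4a can thus be joined through carbon monoxide to a ring-B alkyne that supplies C3 and C2, and either flanking oxygen can become O1.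

**Retrosynthetic reasoning**

19 from 18. The two aryl O–Si bonds are cut last. Silyl ethers are chosen for ring A because a buffered fluoride source is neither acidic enough to ionise the tertiary allylic alcohol nor basic enough to open ring C. The forward step only has to free the C5 and C7 phenols without touching C2.

18 from 16. The C2–H bond is cut, taking the stereocentre back to the planar flavone. Placing this cut late means that no step after it needs heat or base. The forward reaction must deliver hydride to one face of C2 and leave the prenyl and styrenyl alkenes alone, which excludes hydrogenation and points to a chiral copper hydride fed by a hydrosilane.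

16 from 15. The O–Si bonds are cut. The phenols are masked because their acidic protons would quench the hydride catalyst; the tertiary alcohol stays free.

15 from 11, 8 and 12. Three bonds are cut: C4a–C4, C4–C3 and O1–C2. C4 then becomes carbon monoxide 12, ring A comes intact from phloroglucinol 9, and ring B arrives with both side chains finished in alkyne 8, so no side-chain chemistry follows ring closure. The forward reaction has to insert CO before the alkyne couples and has to close the six-membered ring, not the five-membered one. The free triol 10 is not used directly: it is an air- and light-sensitive, very electron-rich iodophenol whose phenoxides would slow oxidative addition and compete for the aroylpalladium intermediate. Its triacetate 11 costs one step and needs no separate deprotection, because the secondary amine that steers the ring closure also removes the acetates.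

11 from 10 from 9. The C–I bond is cut to an electrophilic iodination. All three ring positions of 9 are equivalent, so only the degree of iodination has to be controlled.

8 from 7. The terminal alkyne carbon is cut, leaving a one-carbon homologation of the aldehyde. The formyl group acts as the masked alkyne through the earlier palladium step, where a free alkyne would interfere.

7 from 5 and 6. The aryl–vinyl bond is cut. A Heck coupling with 6 brings in the whole five-carbon chain with its tertiary alcohol in one step, and the E geometry follows from the mechanism.

5 back to 1. The prenyl C=C bond is cut to a cross-metathesis of the allyl group of 4. The methyl ether of 4 goes back to phenol 3. The C5–allyl bond of 3 is cut to a Claisen rearrangement of ether 2, whose regiochemistry is fixed because bromine blocks the other ortho position. Ether 2 comes from 1 by O-allylation.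

**Alternatives that were turned down**

Alternative 1: Ring C is disconnected at O1–C2 and C3–C4 into an ortho-quinone methide of ring A and the ring-B styrene A2. In the forward step a chiral phosphoric acid and an orthoformate ester convert a MOM-protected salicylaldehyde into a methoxy-substituted ortho-quinone methide, which adds A2 to give chromane A1.
- For: ring C, two bonds and the C2 stereocentre come from one convergent step, and the bromine of A1 keeps the acid-labile side chain out until late.
- Against: C4 arrives as a methyl ether and needs two further redox operations to become the ketone. The prenyl alkene of A2 is itself an electron-rich partner for the quinone methide and is exposed to the acid. A2 offers the catalyst no hydrogen-bonding site, so facial control rests on ion pairing alone. MOM removal needs acid, which forces the Heck coupling with 6 to the very end, on a free flavanone that loses C2 under base and heat.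
- Comparison: neither route has a direct precedent for its stereochemical step, and setting C2 during ring formation is the more elegant idea. The chosen route offers a shorter endgame (three steps after the key step), a side chain installed before the heterocycle exists, and a resolution to fall back on.

Alternative 2: Ring A is disconnected at C4a–C5 and built last by an intramolecular Claisen condensation. In the forward step a magnesium alkoxide enolises the keto ester chain of dihydropyranone A4, C4a attacks the ester carbonyl, and loss of methanol with enolisation gives flavanone A3.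
- For: ring A appears with both phenols free and no protecting groups. C2 can be set early by an asymmetric hetero-Diels–Alder reaction of a ring-B aldehyde, which is better precedented than the reduction used here; on that point this alternative is stronger.
- Against: the tricarbonyl chain of A4 has competing cyclisation modes (aldol closure onto the ketone, O-acylation to a pyranone). The alkoxide can eject O1 from the dihydropyranone enolate and destroy C2. A4 needs a long linear preparation of a ring that phloroglucinol 9 supplies ready-made. A3 still needs the late Heck coupling under base.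
- Comparison: the chosen route gives up early, well-precedented stereocontrol and gains a commercial ring A, a more convergent assembly and no base after C2 is set.

Alternative 3: Ring C is disconnected at C4–C4a to a Friedel–Crafts acylation. In the forward step the acid A6 is activated as a mixed anhydride under strongly acidic conditions and acylates ring A ortho to the ether oxygen to give A5.
- For: the stereocentre comes from an asymmetric ketone reduction followed by a Mitsunobu inversion, both well established, and the symmetric ring A removes any regiochemical question. On stereochemical precedent this alternative is stronger than the chosen one.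
- Against: the para-methoxy group of ring B makes the benzylic C–O bond of A6 and A5 ionisable, so both the Mitsunobu step and the strong acid set free during acylation invite scrambling or cleavage at C2. The prenyl alkene and the silyl ethers also meet that acid. A5 again ends with a Heck coupling on a base-sensitive flavanone.
- Comparison: the chosen route avoids acid entirely after the side chains are in place and confines its risk to one late reduction.

Key step: step 9

Assumption: the (S)-enantiomer of the bisphosphine in step 11 is taken to deliver hydride to the Re face of C2, by analogy with cyclic β,β-disubstituted enones; if a first run shows the opposite sense, the (R)-ligand is used and nothing else changes.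

**Route**

Step 1
Reactants: 1 3-bromo-4-hydroxybenzaldehyde
Product: 2 3-bromo-4-(prop-2-enyloxy)benzaldehyde
Conditions: allyl bromide, K2CO3, DMF, rt
Reagents that add atoms: allyl bromide, C=CCBr
Why: Williamson etherification; the phenol para to the formyl group is acidic and its phenoxide is alkylated on oxygen by the allylic bromide.

Step 2
Reactants: 2 3-bromo-4-(prop-2-enyloxy)benzaldehyde
Product: 3 3-bromo-4-hydroxy-5-(prop-2-enyl)benzaldehyde
Conditions: N,N-diethylaniline, 200 °C, sealed vessel
Reagents that add atoms: none
Why: Aromatic Claisen rearrangement; the [3,3] shift can end productively only at C5, the one ortho carbon that carries hydrogen, and tautomerisation restores the phenol.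

Step 3
Reactants: 3 3-bromo-4-hydroxy-5-(prop-2-enyl)benzaldehyde
Product: 4 3-bromo-4-methoxy-5-(prop-2-enyl)benzaldehyde
Conditions: MeI, K2CO3, DMF, 40 °C
Reagents that add atoms: iodomethane, CI
Why: Williamson O-methylation of the phenoxide; it fixes the 4'-methoxy group of ring B before any metal-catalysed step.

Step 4
Reactants: 4 3-bromo-4-methoxy-5-(prop-2-enyl)benzaldehyde
Product: 5 3-bromo-4-methoxy-5-(3-methylbut-2-enyl)benzaldehyde
Conditions: 2-methylbut-2-ene (excess), second-generation Grubbs catalyst (3 mol %), CH2Cl2, 40 °C
Reagents that add atoms: 2-methylbut-2-ene, CC=C(C)C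
Why: Olefin cross-metathesis; the terminal allyl alkene exchanges its CH2 end for the isopropylidene end of the trisubstituted partner and propene escapes. The aldehyde and the aryl bromide are inert to the ruthenium carbene, and the step precedes the Heck coupling so that only one metathesis-active alkene is present.

Step 5
Reactants: 5 3-bromo-4-methoxy-5-(3-methylbut-2-enyl)benzaldehyde; 6 2-methylbut-3-en-2-ol
Product: 7 3-[(E)-3-hydroxy-3-methylbut-1-enyl]-4-methoxy-5-(3-methylbut-2-enyl)benzaldehyde
Conditions: Pd(OAc)2 (5 mol %), P(o-tol)3 (10 mol %), Et3N, DMF, 100 °C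
Reagents that add atoms: none
Why: Mizoroki–Heck coupling; the aryl group adds to the terminal carbon of 6, and because the carbinol carbon has no hydrogen, syn β-hydride elimination can only go towards the benzylic side, giving the E-alkene without migration. The trisubstituted prenyl alkene is too hindered to insert.

Step 6
Reactants: 7 3-[(E)-3-hydroxy-3-methylbut-1-enyl]-4-methoxy-5-(3-methylbut-2-enyl)benzaldehyde
Product: 8 (E)-4-[5-ethynyl-2-methoxy-3-(3-methylbut-2-enyl)phenyl]-2-methylbut-3-en-2-ol
Conditions: dimethyl (1-diazo-2-oxopropyl)phosphonate, K2CO3, MeOH, 0 °C → rt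
Reagents that add atoms: dimethyl (1-diazo-2-oxopropyl)phosphonate, CC(=O)C(=[N+]=[N-])P(=O)(OC)OC
Why: Seyferth–Gilbert homologation in its Ohira–Bestmann form; methanolysis of the acetyl group releases the diazomethylphosphonate anion, which olefinates the aldehyde, and loss of dinitrogen with a 1,2-hydrogen shift gives the terminal alkyne. The carbonate base leaves the tertiary alcohol and both alkenes untouched.

Step 7
Reactants: 9 benzene-1,3,5-triol (phloroglucinol)
Product: 10 2-iodobenzene-1,3,5-triol
Conditions: I2 (1.0 equiv), NaHCO3, THF–H2O, 0 °C
Reagents that add atoms: iodine, II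
Why: Electrophilic aromatic iodination; the three ring CH positions are equivalent, and one equivalent of iodine at 0 °C should stop at the mono-iodide. The product is sensitive to air and light and is taken crude into step 8.

Step 8
Reactants: 10 2-iodobenzene-1,3,5-triol
Product: 11 2-iodobenzene-1,3,5-triyl triacetate
Conditions: Ac2O, pyridine, DMAP (cat.), CH2Cl2, 0 °C → rt
Reagents that add atoms: acetic anhydride, CC(=O)OC(C)=O
Why: O-acylation of the three phenols; the triacetate is no longer prone to oxidation or loss of iodine, and iodophenol acetates are established partners for the carbonylative annulation.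

Step 9
Reactants: 11 2-iodobenzene-1,3,5-triyl triacetate; 8 (E)-4-[5-ethynyl-2-methoxy-3-(3-methylbut-2-enyl)phenyl]-2-methylbut-3-en-2-ol; 12 carbon monoxide
Product: 15 5,7-dihydroxy-2-[3-[(E)-3-hydroxy-3-methylbut-1-enyl]-4-methoxy-5-(3-methylbut-2-enyl)phenyl]chromen-4-one, via ynone triacetate 13 (not isolated), via enaminone 14 (not isolated)
Conditions: PdCl2(PPh3)2 (5 mol %), Et3N, CO (1 atm), THF, 40 °C; then Et2NH, 50 °C
Reagents that add atoms: none
Why: The divalent palladium precatalyst is reduced in the flask to zerovalent palladium, which inserts into the C–I bond of 11; CO insertion gives an aroylpalladium species, and amine-assisted transfer of the terminal alkyne 8 followed by reductive elimination gives ynone 13, forming C4a–C4 and C4–C3 (copper-free carbonylative Sonogashira coupling). The closest known reaction type is the carbonylative annulation of 2-iodophenols and their acetates with terminal arylacetylenes and CO to flavones. Diethylamine then adds to the ynone in conjugate fashion and cleaves the three aryl acetates by aminolysis, giving enaminone 14. Ring C closes when a phenol oxygen flanking the ketone attacks C2 of the enaminone and diethylamine is expelled, an addition–elimination that is the stepwise equivalent of a 6-endo-dig closure and forms O1–C2. No stereocentre is created. Carbonylative coupling has to beat direct aryl–alkyne coupling: the two ortho acetoxy groups slow alkyne transfer to the arylpalladium species while CO insertion relieves the crowding, and copper is left out. Flavone has to beat aurone: the phenols stay acetylated until the secondary amine is present, and in enaminone 14 the β-carbon is the only electrophilic position, so the 5-exo mode has no acceptor. The regiochemistry of closure needs no control, because the iodine of 11 lies on the mirror plane between two identical acetoxy groups; the flanking oxygen that is not used becomes 5-OH and the para oxygen becomes 7-OH.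

Step 10
Reactants: 15 5,7-dihydroxy-2-[3-[(E)-3-hydroxy-3-methylbut-1-enyl]-4-methoxy-5-(3-methylbut-2-enyl)phenyl]chromen-4-one
Product: 16 5,7-bis(tert-butyldimethylsilyloxy)-2-[3-[(E)-3-hydroxy-3-methylbut-1-enyl]-4-methoxy-5-(3-methylbut-2-enyl)phenyl]chromen-4-one
Conditions: TBSCl (3 equiv), imidazole, DMAP (cat.), DMF, 40 °C
Reagents that add atoms: tert-butyldimethylsilyl chloride, CC(C)(C)[Si](C)(C)Cl
Why: Silylation of both phenols; the 7-OH reacts readily and the hydrogen-bonded 5-OH more slowly, hence the excess and gentle warming, while the tertiary alcohol is too hindered for the silyl chloride. The acidic phenol protons that would quench the copper hydride are thereby removed.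

Step 11
Reactants: 16 5,7-bis(tert-butyldimethylsilyloxy)-2-[3-[(E)-3-hydroxy-3-methylbut-1-enyl]-4-methoxy-5-(3-methylbut-2-enyl)phenyl]chromen-4-one
Product: 18 (2S)-5,7-bis(tert-butyldimethylsilyloxy)-2-[3-[(E)-3-hydroxy-3-methylbut-1-enyl]-4-methoxy-5-(3-methylbut-2-enyl)phenyl]-2,3-dihydrochromen-4-one, via silyl enol ether 17 (not isolated)
Conditions: Cu(OAc)2 (5 mol %), (S)-DTBM-SEGPHOS (5.5 mol %), (EtO)2MeSiH (4 equiv), toluene, 0 °C → rt; then AcOH, THF–H2O, 0 °C
Reagents that add atoms: none
Why: Proposed new method: the silane turns Cu(OAc)2 and the bisphosphine into a ligated monovalent copper hydride that adds hydride to C2 of the vinylogous ester, and the oxygen-bound copper enolate is turned over by the silane to silyl enol ether 17, which is hydrolysed only on work-up, so C3 is protonated after the metal has left and the β-aryloxy enolate has little chance to eject O1; the closest known reaction type is the asymmetric copper hydride 1,4-reduction of 2-alkylchromones and of cyclic β,β-disubstituted enones, and what is untested is the 2-aryl group of a flavone. C2 is set by the axially chiral bisphosphine, which has to tell the ring-B aryl group from O1 and deliver hydride to the Re face of C2 to give 2S (ligand enantiomer as assumed above). The conjugated enone should react well before the isolated prenyl alkene or the hindered 1,2-disubstituted styrenyl alkene is hydrocuprated, and the free tertiary alcohol is tolerated as tert-butanol is when used as an additive in such reductions; any silyl ether it forms with the silane is cleaved on work-up or in step 12.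

Step 12
Reactants: 18 (2S)-5,7-bis(tert-butyldimethylsilyloxy)-2-[3-[(E)-3-hydroxy-3-methylbut-1-enyl]-4-methoxy-5-(3-methylbut-2-enyl)phenyl]-2,3-dihydrochromen-4-one
Product: 19 (2S)-5,7-dihydroxy-2-[3-[(E)-3-hydroxy-3-methylbut-1-enyl]-4-methoxy-5-(3-methylbut-2-enyl)phenyl]-2,3-dihydrochromen-4-one
Conditions: Bu4NF, AcOH (1:1), THF, 0 °C
Reagents that add atoms: none
Why: Fluoride-mediated cleavage of the two aryl silyl ethers; acetic acid buffers the phenoxides as they form, so ring C is not opened by β-elimination and C2 should keep its configuration. The medium is far too weakly acidic to ionise the tertiary allylic alcohol.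

**Compound list**

1 | 3-bromo-4-hydroxybenzaldehyde | O=Cc1ccc(O)c(Br)c1 | starting material
2 | 3-bromo-4-(prop-2-enyloxy)benzaldehyde | O=Cc1ccc(OCC=C)c(Br)c1 | intermediate
3 | 3-bromo-4-hydroxy-5-(prop-2-enyl)benzaldehyde | O=Cc1cc(Br)c(O)c(CC=C)c1 | intermediate
4 | 3-bromo-4-methoxy-5-(prop-2-enyl)benzaldehyde | COc1c(Br)cc(C=O)cc1CC=C | intermediate
5 | 3-bromo-4-methoxy-5-(3-methylbut-2-enyl)benzaldehyde | COc1c(Br)cc(C=O)cc1CC=C(C)C | intermediate
6 | 2-methylbut-3-en-2-ol | C=CC(C)(C)O | starting material
7 | 3-[(E)-3-hydroxy-3-methylbut-1-enyl]-4-methoxy-5-(3-methylbut-2-enyl)benzaldehyde | COc1c(/C=C/C(C)(C)O)cc(C=O)cc1CC=C(C)C | intermediate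
8 | (E)-4-[5-ethynyl-2-methoxy-3-(3-methylbut-2-enyl)phenyl]-2-methylbut-3-en-2-ol | COc1c(/C=C/C(C)(C)O)cc(C#C)cc1CC=C(C)C | intermediate
9 | benzene-1,3,5-triol (phloroglucinol) | Oc1cc(O)cc(O)c1 | starting material
10 | 2-iodobenzene-1,3,5-triol | Oc1cc(O)c(I)c(O)c1 | intermediate
11 | 2-iodobenzene-1,3,5-triyl triacetate | CC(=O)Oc1cc(OC(C)=O)c(I)c(OC(C)=O)c1 | intermediate
12 | carbon monoxide | [C-]#[O+] | starting material
13 | 2-[3-[3-[(E)-3-hydroxy-3-methylbut-1-enyl]-4-methoxy-5-(3-methylbut-2-enyl)phenyl]prop-2-ynoyl]benzene-1,3,5-triyl triacetate (formed in step 9, not isolated) | COc1c(/C=C/C(C)(C)O)cc(C#CC(=O)c2c(OC(C)=O)cc(OC(C)=O)cc2OC(C)=O)cc1CC=C(C)C | intermediate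
14 | (E)-3-(diethylamino)-3-[3-[(E)-3-hydroxy-3-methylbut-1-enyl]-4-methoxy-5-(3-methylbut-2-enyl)phenyl]-1-(2,4,6-trihydroxyphenyl)prop-2-en-1-one (formed in step 9, not isolated; the enaminone double bond is drawn E and can isomerise) | CCN(CC)/C(=C/C(=O)c1c(O)cc(O)cc1O)c1cc(CC=C(C)C)c(OC)c(/C=C/C(C)(C)O)c1 | intermediate
15 | 5,7-dihydroxy-2-[3-[(E)-3-hydroxy-3-methylbut-1-enyl]-4-methoxy-5-(3-methylbut-2-enyl)phenyl]chromen-4-one | COc1c(/C=C/C(C)(C)O)cc(C2=CC(=O)c3c(O)cc(O)cc3O2)cc1CC=C(C)C | intermediate
16 | 5,7-bis(tert-butyldimethylsilyloxy)-2-[3-[(E)-3-hydroxy-3-methylbut-1-enyl]-4-methoxy-5-(3-methylbut-2-enyl)phenyl]chromen-4-one | COc1c(/C=C/C(C)(C)O)cc(C2=CC(=O)c3c(O[Si](C)(C)C(C)(C)C)cc(O[Si](C)(C)C(C)(C)C)cc3O2)cc1CC=C(C)C | intermediate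
17 | (2S)-5,7-bis(tert-butyldimethylsilyloxy)-4-[diethoxy(methyl)silyloxy]-2-[3-[(E)-3-hydroxy-3-methylbut-1-enyl]-4-methoxy-5-(3-methylbut-2-enyl)phenyl]-2H-chromene (formed in step 11, not isolated) | COc1c(/C=C/C(C)(C)O)cc([C@@H]2C=C(O[Si](C)(OCC)OCC)c3c(O[Si](C)(C)C(C)(C)C)cc(O[Si](C)(C)C(C)(C)C)cc3O2)cc1CC=C(C)C | intermediate
18 | (2S)-5,7-bis(tert-butyldimethylsilyloxy)-2-[3-[(E)-3-hydroxy-3-methylbut-1-enyl]-4-methoxy-5-(3-methylbut-2-enyl)phenyl]-2,3-dihydrochromen-4-one | COc1c(/C=C/C(C)(C)O)cc([C@@H]2CC(=O)c3c(O[Si](C)(C)C(C)(C)C)cc(O[Si](C)(C)C(C)(C)C)cc3O2)cc1CC=C(C)C | intermediate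
19 | (2S)-5,7-dihydroxy-2-[3-[(E)-3-hydroxy-3-methylbut-1-enyl]-4-methoxy-5-(3-methylbut-2-enyl)phenyl]-2,3-dihydrochromen-4-one | COc1c(/C=C/C(C)(C)O)cc([C@@H]2CC(=O)c3c(O)cc(O)cc3O2)cc1CC=C(C)C | target

**Step count and uncertain steps**

Total: 12 steps. Longest linear sequence: 10 steps (steps 1–6, then 9–12, from 1).

Step 11 (the step labelled as a new method) is the least certain.
- What may go wrong: hydride transfer to C2 may be slow or poorly face-selective, because the ring-B aryl group conjugates with the enone and gives the ligand an aryl/oxygen pair to distinguish instead of an alkyl/oxygen pair. The metal enolate may eject O1, opening ring C to a chalcone that is then over-reduced. Hydrocupration of the styrenyl alkene may compete if the enone reacts slowly.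
- Fallback (known chemistry, resolution instead of asymmetric reduction): it sets out from 16. Conjugate hydride reduction with LiBH(s-Bu)3 in THF at −78 °C, the standard 1,4-reduction of chromones and isoflavones, quenched cold with acetic acid, should give racemic 5,7-bis(tert-butyldimethylsilyloxy)-2-[3-[(E)-3-hydroxy-3-methylbut-1-enyl]-4-methoxy-5-(3-methylbut-2-enyl)phenyl]-2,3-dihydrochromen-4-one F1. Kinetic resolution by transfer hydrogenation, an established method for racemic flavanones, with Cp*RhCl[(R,R)-TsDPEN] and HCO2H–Et3N in ethyl acetate is expected to reduce the 2R ketone to the cis alcohol (2R,4R)-5,7-bis(tert-butyldimethylsilyloxy)-2-[3-[(E)-3-hydroxy-3-methylbut-1-enyl]-4-methoxy-5-(3-methylbut-2-enyl)phenyl]chroman-4-ol F2 and leave the 2S ketone. The sense of the resolution has to be checked. The unreduced ketone is 18, where the route is rejoined, at the cost of half the material.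

Step 9 (key step).
- What may go wrong: oxidative addition at the iodide flanked by two acetoxy groups may stall, so that direct aryl–alkyne coupling without CO uptake or alkyne oligomerisation takes over. Acetates may also be lost before the ynone has formed, exposing phenoxides to the aroylpalladium species.
- Fallback (preformed acyl group instead of CO): it sets out from 8. Commercial 2,4,6-trihydroxybenzoic acid is acetylated (Ac2O, pyridine, 0 °C) to 2,4,6-triacetoxybenzoic acid F3, which oxalyl chloride with catalytic DMF converts into 2,4,6-triacetoxybenzoyl chloride F4. Acyl Sonogashira coupling of F4 with 8 (PdCl2(PPh3)2, CuI, Et3N, THF, rt) gives ynone 13, where the route is rejoined; the diethylamine stage of step 9 then leads to 15.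

Step 10.
- What may go wrong: silylation of the hydrogen-bonded 5-OH may stay incomplete, or the 5-O-silyl group may be lost during purification on silica.
- Fallback (transient protection carried through without isolation): it sets out from 15. N,O-bis(trimethylsilyl)acetamide in MeCN at 60 °C silylates all three hydroxyls to 5,7-bis(trimethylsilyloxy)-2-[4-methoxy-3-[(E)-3-methyl-3-(trimethylsilyloxy)but-1-enyl]-5-(3-methylbut-2-enyl)phenyl]chromen-4-one F5. After evaporation, the crude material is reduced under the conditions of step 11 to (2S)-5,7-bis(trimethylsilyloxy)-2-[4-methoxy-3-[(E)-3-methyl-3-(trimethylsilyloxy)but-1-enyl]-5-(3-methylbut-2-enyl)phenyl]-2,3-dihydrochromen-4-one F6. The buffered fluoride of step 12 then removes all three trimethylsilyl groups and the route is rejoined at 19.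

Step 5.
- What may go wrong: the tertiary allylic alcohol may eliminate water at 100 °C in the presence of the ammonium salt, or a palladium hydride may move the prenyl double bond into conjugation.
- Fallback (cross-coupling with a preformed E-alkenyl unit instead of a Heck reaction): it sets out from 5. Suzuki–Miyaura coupling with commercial (E)-2-methyl-4-(4,4,5,5-tetramethyl-1,3,2-dioxaborolan-2-yl)but-3-en-2-ol (Pd(dppf)Cl2, K2CO3, dioxane–H2O, 80 °C) gives 7 directly, where the route is rejoined; no new intermediate is made.

**Further compounds**

F1 | step 11 | racemic 5,7-bis(tert-butyldimethylsilyloxy)-2-[3-[(E)-3-hydroxy-3-methylbut-1-enyl]-4-methoxy-5-(3-methylbut-2-enyl)phenyl]-2,3-dihydrochromen-4-one | COc1c(/C=C/C(C)(C)O)cc(C2CC(=O)c3c(O[Si](C)(C)C(C)(C)C)cc(O[Si](C)(C)C(C)(C)C)cc3O2)cc1CC=C(C)C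
F2 | step 11 | (2R,4R)-5,7-bis(tert-butyldimethylsilyloxy)-2-[3-[(E)-3-hydroxy-3-methylbut-1-enyl]-4-methoxy-5-(3-methylbut-2-enyl)phenyl]chroman-4-ol | COc1c(/C=C/C(C)(C)O)cc([C@H]2C[C@@H](O)c3c(O[Si](C)(C)C(C)(C)C)cc(O[Si](C)(C)C(C)(C)C)cc3O2)cc1CC=C(C)C
F3 | step 9 | 2,4,6-triacetoxybenzoic acid | CC(=O)Oc1cc(OC(C)=O)c(C(=O)O)c(OC(C)=O)c1
F4 | step 9 | 2,4,6-triacetoxybenzoyl chloride | CC(=O)Oc1cc(OC(C)=O)c(C(Cl)=O)c(OC(C)=O)c1
F5 | step 10 | 5,7-bis(trimethylsilyloxy)-2-[4-methoxy-3-[(E)-3-methyl-3-(trimethylsilyloxy)but-1-enyl]-5-(3-methylbut-2-enyl)phenyl]chromen-4-one | COc1c(/C=C/C(C)(C)O[Si](C)(C)C)cc(C2=CC(=O)c3c(O[Si](C)(C)C)cc(O[Si](C)(C)C)cc3O2)cc1CC=C(C)C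
F6 | step 10 | (2S)-5,7-bis(trimethylsilyloxy)-2-[4-methoxy-3-[(E)-3-methyl-3-(trimethylsilyloxy)but-1-enyl]-5-(3-methylbut-2-enyl)phenyl]-2,3-dihydrochromen-4-one | COc1c(/C=C/C(C)(C)O[Si](C)(C)C)cc([C@@H]2CC(=O)c3c(O[Si](C)(C)C)cc(O[Si](C)(C)C)cc3O2)cc1CC=C(C)C
F0 | step 5 | none | none
A1 | alternative 1 | (2S,4S)-2-[3-bromo-4-methoxy-5-(3-methylbut-2-enyl)phenyl]-4-methoxy-5,7-bis(methoxymethoxy)chromane | COc1c(Br)cc([C@@H]2C[C@H](OC)c3c(OCOC)cc(OCOC)cc3O2)cc1CC=C(C)C
A2 | alternative 1 | 1-bromo-5-ethenyl-2-methoxy-3-(3-methylbut-2-enyl)benzene | COc1c(Br)cc(C=C)cc1CC=C(C)C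
A3 | alternative 2 | (2S)-2-[3-bromo-4-methoxy-5-(3-methylbut-2-enyl)phenyl]-5,7-dihydroxychroman-4-one | COc1c(Br)cc([C@@H]2CC(=O)c3c(O)cc(O)cc3O2)cc1CC=C(C)C
A4 | alternative 2 | methyl 4-[(2S)-2-[3-bromo-4-methoxy-5-(3-methylbut-2-enyl)phenyl]-4-oxo-2,3-dihydropyran-6-yl]-3-oxobutanoate | COc1c(Br)cc([C@@H]2CC(=O)C=C(CC(=O)CC(=O)OC)O2)cc1CC=C(C)C
A5 | alternative 3 | (2S)-2-[3-bromo-4-methoxy-5-(3-methylbut-2-enyl)phenyl]-5,7-bis(tert-butyldimethylsilyloxy)chroman-4-one | COc1c(Br)cc([C@@H]2CC(=O)c3c(O[Si](C)(C)C(C)(C)C)cc(O[Si](C)(C)C(C)(C)C)cc3O2)cc1CC=C(C)C
A6 | alternative 3 | (3S)-3-[3,5-bis(tert-butyldimethylsilyloxy)phenoxy]-3-[3-bromo-4-methoxy-5-(3-methylbut-2-enyl)phenyl]propanoic acid | COc1c(Br)cc([C@H](CC(=O)O)Oc2cc(O[Si](C)(C)C(C)(C)C)cc(O[Si](C)(C)C(C)(C)C)c2)cc1CC=C(C)C
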